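**Retrosynthetic overview**
1. The two oxiranes come last, by peracid epoxidation of a (1(10)-ring-cis, 2Z, 4E)-triene 12,6α-lactone; the lactone comes from a 6,12-diol and the C14 ester from carbonylation of a C10 alkenyl bromide.
2. The 8β-ester is made by SN2 inversion of an 8α-bromo-9-ketone with epoxyangelate (acid from angelic acid by Sharpless epoxidation); the 9α-OH by Felkin reduction.
3. The ten-membered ring is made by anionic oxy-Cope ring expansion of a trans-1,2-dialkenylcyclohexa-2,4-dienol (breaks C9–C4, forms C6–C7, transfers chirality, gives 4E), with bromination of the resulting enolate.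
4. That dienol comes from a 6,6-disubstituted cyclohexa-2,4-dienone made by enantioselective dearomative ortho-C-allylation of 2-bromo-6-methylphenol (from o-cresol); the arene supplies C9, C10, C1–C4, C15, the C9 oxygen and both cis olefins.
5. Ring order: six-membered carbocycle (from the arene) → ten-membered carbocycle → γ-lactone → two oxiranes.

Assumption: locants C1–C15 follow germacranolide numbering of the target (C1=C10 ring-cis olefin with C14 ester; C2/C3 and C4/C5 oxiranes; C15 methyl on C4; C6 lactone O; C7; C8 acyloxy; C9 OAc; C11–C13 methylene-lactone carbons), α/β as usually drawn (target: 6α-O, 7β-C11, 8β-O, 9α-O, 2α,3α- and 4α,5β-oxiranes); TBS = tert-butyldimethylsilyl; 1, 7, 9, 17 and all reagents are taken as commercial.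

**Step 1**
Reactants: 1 o-cresol (2-methylphenol)
Product: 2 2-bromo-6-methylphenol
Conditions: NBS, i-Pr2NH (10 mol%), CH2Cl2, 0 °C
Reagents that add atoms: N-bromosuccinimide, O=C1CCC(=O)N1Br
Why: Amine-mediated ortho-selective electrophilic aromatic bromination, in which the N-bromoamine delivers bromine through a hydrogen-bonded phenol complex to the only free ortho position.

**Step 2**
Reactants: 2 2-bromo-6-methylphenol
Product: 3 (6R)-6-allyl-2-bromo-6-methylcyclohexa-2,4-dien-1-one
Conditions: Pd2(dba)3 (2.5 mol%), (S)-t-BuPHOX (6 mol%), allyl methyl carbonate, toluene, 0 °C, stopped at full conversion, product kept cold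
Reagents that add atoms: allyl methyl carbonate, C=CCOC(=O)OC
Why: Proposed new method: methoxide released on ionization of the carbonate deprotonates 2, and the O-bound palladium phenoxide/π-allyl pair collapses by an inner-sphere seven-membered reductive elimination that can reach only an ortho carbon; the electron-richer methyl-bearing carbon is allylated rather than the C–Br carbon, and the PHOX pocket differentiates the two ring faces at C4 as it does for a tetrasubstituted enolate, setting the quaternary centre (the (S)-ligand is expected to give 6R by analogy with 2-methylcyclohexanone enolates, the antipodal ligand is used if not); the product cannot re-aromatize by tautomerization and the 2-bromo group suppresses Diels–Alder dimerization; closest known reactions are the PHOX–palladium allylation of tetrasubstituted ketone enolates and the palladium-catalysed allylic dearomatization of 1-substituted 2-naphthols.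

**Step 3**
Reactants: 3 (6R)-6-allyl-2-bromo-6-methylcyclohexa-2,4-dien-1-one
Product: 5 2-[(1R)-3-bromo-1-methyl-2-oxocyclohexa-3,5-dien-1-yl]acetaldehyde, via secondary ozonide 4 (not isolated)
Conditions: O3 (1 equiv), CH2Cl2, −78 °C; then Me2S, −78 °C → rt
Reagents that add atoms: ozone, [O-][O+]=O
Why: Chemoselective ozonolysis (Criegee mechanism) of the isolated monosubstituted olefin, which is far more electron-rich than the carbonyl- and bromine-deactivated ring olefins; the quaternary centre is untouched.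

**Step 4**
Reactants: 5 2-[(1R)-3-bromo-1-methyl-2-oxocyclohexa-3,5-dien-1-yl]acetaldehyde
Product: 6 (6S)-2-bromo-6-methyl-6-[(E)-2-(TBS-oxy)ethenyl]cyclohexa-2,4-dien-1-one (same spatial arrangement as 3)
Conditions: TBSOTf, Et3N, CH2Cl2, −78 → 0 °C
Reagents that add atoms: tert-butyldimethylsilyl triflate, CC(C)(C)[Si](C)(C)OS(=O)(=O)C(F)(F)F
Why: Soft enolization/O-silylation of the only enolizable carbonyl (the dienone has no α-hydrogen); the E enol ether is favoured because the quaternary ring carbon avoids the position cis to the silyloxy group.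

**Step 5**
Reactants: 7 2-bromoprop-2-en-1-ol
Product: 8 (2-bromoprop-2-enyloxy)(tert-butyl)dimethylsilane
Conditions: TBSCl, imidazole, DMF, rt
Reagents that add atoms: tert-butyldimethylsilyl chloride, CC(C)(C)[Si](C)(C)Cl
Why: Standard imidazole-catalysed silyl ether protection.

**Step 6**
Reactants: 8 (2-bromoprop-2-enyloxy)(tert-butyl)dimethylsilane; 9 (E)-1,2-bis(tributylstannyl)ethene (3 equiv)
Product: 10 tributyl[(1E)-3-(TBS-oxymethyl)buta-1,3-dien-1-yl]stannane
Conditions: Pd(PPh3)4 (5 mol%), toluene, 90 °C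
Reagents that add atoms: none
Why: Stille cross-coupling in which the excess bis-stannane couples once, with retention of the E geometry of the ethene unit.

**Step 7**
Reactants: 10 tributyl[(1E)-3-(TBS-oxymethyl)buta-1,3-dien-1-yl]stannane; 6 (6S)-2-bromo-6-methyl-6-[(E)-2-(TBS-oxy)ethenyl]cyclohexa-2,4-dien-1-one
Product: 13 (1R,6S)-2-bromo-1-[(1E)-3-(TBS-oxymethyl)buta-1,3-dien-1-yl]-6-[(E)-2-(TBS-oxy)ethenyl]-6-methylcyclohexa-2,4-dien-1-ol (the two alkenyl groups trans), via dienyllithium 11 (not isolated), via lithium alkoxide 12 (not isolated)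
Conditions: n-BuLi (1.0 equiv), THF, −78 °C; then 6, −78 °C; H2O quench at −78 °C
Reagents that add atoms: none
Why: Tin–lithium exchange followed by 1,2-carbonyl addition of the hard alkenyllithium (α-bromo enones add 1,2); the nucleophile enters anti to the larger silyloxyvinyl group (Felkin-type), i.e. syn to methyl, which sets C9 and gives the trans-dialkenyl carbinol.

**Step 8**
Reactants: 13 the (1R,6S)-dienol
Product: 16 8α,10-dibromo-6α,12-bis(TBS-oxy)-14-norgermacra-1(10),2,4,11(13)-tetraen-9-one (7α-H; 1(10)-ring-cis, 2Z, 4E), via potassium alkoxide 14 (not isolated), via potassium enolate 15 (not isolated)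
Conditions: KN(SiMe3)2, 18-crown-6, THF, −78 → −30 °C; then NBS, −78 °C
Reagents that add atoms: N-bromosuccinimide, O=C1CCC(=O)N1Br
Why: Anionic oxy-Cope rearrangement through the chair transition state open only to the two exocyclic E-alkenyl groups (both substituents equatorial; the [3,3] paths through ring olefins are boat-constrained), which breaks C9–C4, forms C6–C7, transfers the C4/C9 chirality to C6 (α-O) and C7 (β-C) and gives the 4E olefin; the crossed-conformer enolate is then brominated on its exposed outer face to give the 8α-bromide.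

**Step 9**
Reactants: 17 angelic acid, (Z)-2-methylbut-2-enoic acid
Product: 18 (Z)-2-methylbut-2-en-1-ol
Conditions: LiAlH4, Et2O, 0 °C; then H2O
Reagents that add atoms: none
Why: Hydride reduction of the carboxylic acid with retention of the Z olefin geometry.

**Step 10**
Reactants: 18 (Z)-2-methylbut-2-en-1-ol
Product: 19 [(2R,3S)-2,3-dimethyloxiran-2-yl]methanol
Conditions: Ti(OiPr)4 (10 mol%), D-(−)-diethyl tartrate (12 mol%), t-BuOOH, 4 Å MS, CH2Cl2, −20 °C
Reagents that add atoms: tert-butyl hydroperoxide, CC(C)(C)OO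
Why: Sharpless asymmetric epoxidation, the D-(−)-tartrate catalyst choosing the olefin face that gives the (2R,3S)-epoxy alcohol, with the cis methyl/CH2OH relation fixed by the Z olefin.

**Step 11**
Reactants: 19 [(2R,3S)-2,3-dimethyloxiran-2-yl]methanol
Product: 21 (2S,3S)-2,3-dimethyloxirane-2-carboxylic acid, via epoxy aldehyde 20 (not isolated)
Conditions: RuCl3 (2 mol%), NaIO4, CCl4/MeCN/H2O, rt
Reagents that add atoms: water, O (oxygen source via the aldehyde hydrate)
Why: RuO4-catalysed oxidation of the primary alcohol to the acid without touching the oxirane stereocentres (the descriptor at C2 changes only by priority).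

**Step 12**
Reactants: 16 the 8α,10-dibromo ketone; 21 (2S,3S)-2,3-dimethyloxirane-2-carboxylic acid
Product: 23 10-bromo-8β-[(2S,3S)-2,3-dimethyloxirane-2-carbonyloxy]-6α,12-bis(TBS-oxy)-14-norgermacra-1(10),2,4,11(13)-tetraen-9-one, via cesium carboxylate 22 (not isolated)
Conditions: Cs2CO3 (0.5 equiv per 21), DMF, 0 °C; then 16, 0 °C → rt
Reagents that add atoms: none
Why: SN2 displacement of the activated α-bromo ketone by the soft cesium carboxylate with inversion at C8, turning 8α-Br into the required 8β-acyloxy group (no Favorskii path because C10 is sp2).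

**Step 13**
Reactants: 23 the 8β-acyloxy-9-ketone
Product: 24 10-bromo-8β-[(2S,3S)-2,3-dimethyloxirane-2-carbonyloxy]-6α,12-bis(TBS-oxy)-14-norgermacra-1(10),2,4,11(13)-tetraen-9α-ol
Conditions: NaBH4, CeCl3·7H2O, MeOH, −78 °C; AcOH quench
Reagents that add atoms: none
Why: Luche 1,2-reduction of the α-bromo enone, with hydride attacking anti to the C8–O bond (polar Felkin–Anh) to give the 8,9-trans (9α) alcohol.

**Step 14**
Reactants: 24 the 10-bromo-9α-ol
Product: 25 methyl 9α-hydroxy-8β-[(2S,3S)-2,3-dimethyloxirane-2-carbonyloxy]-6α,12-bis(TBS-oxy)germacra-1(10),2,4,11(13)-tetraen-14-oate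
Conditions: Pd(OAc)2 (5 mol%), Xantphos (6 mol%), CO (1 atm), MeOH, i-Pr2NEt, toluene, 45 °C
Reagents that add atoms: carbon monoxide, [C-]#[O+]; methanol, CO
Why: Palladium-catalysed methoxycarbonylation (oxidative addition into the alkenyl C–Br bond, CO insertion, methanolysis) with retention of the ring-cis olefin; the free allylic alcohol is not ionized and 45 °C is mild enough for the conjugated triene.

**Step 15**
Reactants: 25 the 9α-hydroxy methyl ester
Product: 26 methyl 9α-acetoxy-8β-[(2S,3S)-2,3-dimethyloxirane-2-carbonyloxy]-6α,12-bis(TBS-oxy)germacra-1(10),2,4,11(13)-tetraen-14-oate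
Conditions: Ac2O, pyridine, DMAP (cat.), CH2Cl2, 0 °C
Reagents that add atoms: acetic anhydride, CC(=O)OC(C)=O
Why: DMAP-catalysed acylation of the secondary allylic alcohol with retention at C9.

**Step 16**
Reactants: 26 the bis-silyl ether
Product: 27 methyl 9α-acetoxy-8β-[(2S,3S)-2,3-dimethyloxirane-2-carbonyloxy]-6α,12-dihydroxygermacra-1(10),2,4,11(13)-tetraen-14-oate
Conditions: Et3N·3HF, MeCN/THF, rt
Reagents that add atoms: none
Why: Fluoride-mediated cleavage of both silyl ethers under nearly neutral conditions that spare the esters and the oxirane.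

**Step 17**
Reactants: 27 the 6,12-diol
Product: 30 methyl 9α-acetoxy-8β-[(2S,3S)-2,3-dimethyloxirane-2-carbonyloxy]germacra-1(10),2,4,11(13)-tetraen-12,6α-olid-14-oate, via hydroxy enal 28 (not isolated), via lactol 29 (not isolated)
Conditions: TEMPO (20 mol%), PhI(OAc)2 (2.5 equiv), CH2Cl2, rt
Reagents that add atoms: none
Why: TEMPO/PhI(OAc)2 oxidative lactonization: the primary allylic alcohol is oxidized selectively, the aldehyde is trapped by the 6α-OH as a lactol, and this is oxidized to the trans-fused α-methylene-γ-butyrolactone, leaving C6 and C7 unchanged.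

**Step 18**
Reactants: 30 the triene lactone
Product: 32 CNP0077535.2, methyl 9α-acetoxy-8β-[(2S,3S)-2,3-dimethyloxirane-2-carbonyloxy]-2α,3α:4α,5β-diepoxygermacra-1(10),11(13)-dien-12,6α-olid-14-oate, via 4,5-monoepoxide 31 (not isolated)
Conditions: mCPBA (2.5 equiv), CH2Cl2, 0 °C → rt
Reagents that add atoms: 3-chloroperoxybenzoic acid, OOC(=O)c1cccc(Cl)c1
Why: Stereospecific Prilezhaev epoxidation: the electron-rich 4E olefin reacts first on its outer face anti to C7 in the allylic-strain-minimized conformer (H6 eclipsing the olefin, as in costunolide-type lactones) to give the 4α,5β-oxirane, then the cis 2,3-olefin is attacked on the α face opposite the C4 methyl; the enoate and methylene lactone are too electron-poor to react.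

**Compound list**
1 | o-cresol (2-methylphenol) | Cc1ccccc1O | starting material
2 | 2-bromo-6-methylphenol | Cc1cccc(Br)c1O | intermediate
3 | (6R)-6-allyl-2-bromo-6-methylcyclohexa-2,4-dien-1-one | C=CC[C@]1(C)C=CC=C(Br)C1=O | intermediate
4 | (6R)-2-bromo-6-methyl-6-(1,2,4-trioxolan-3-ylmethyl)cyclohexa-2,4-dien-1-one (secondary ozonide, trioxolane carbon unassigned) | C1(OCOO1)C[C@]2(C)C=CC=C(Br)C2=O | intermediate
5 | 2-[(1R)-3-bromo-1-methyl-2-oxocyclohexa-3,5-dien-1-yl]acetaldehyde | O=CC[C@]1(C)C=CC=C(Br)C1=O | intermediate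
6 | (6S)-2-bromo-6-methyl-6-[(E)-2-(TBS-oxy)ethenyl]cyclohexa-2,4-dien-1-one | CC(C)(C)[Si](C)(C)O/C=C/[C@]1(C)C=CC=C(Br)C1=O | intermediate
7 | 2-bromoprop-2-en-1-ol | OCC(Br)=C | starting material
8 | (2-bromoprop-2-enyloxy)(tert-butyl)dimethylsilane | C=C(Br)CO[Si](C)(C)C(C)(C)C | intermediate
9 | (E)-1,2-bis(tributylstannyl)ethene | CCCC[Sn](CCCC)(CCCC)/C=C/[Sn](CCCC)(CCCC)CCCC | starting material
10 | tributyl[(1E)-3-(TBS-oxymethyl)buta-1,3-dien-1-yl]stannane | CCCC[Sn](CCCC)(CCCC)/C=C/C(=C)CO[Si](C)(C)C(C)(C)C | intermediate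
11 | [(1E)-3-(TBS-oxymethyl)buta-1,3-dien-1-yl]lithium | [Li]/C=C/C(=C)CO[Si](C)(C)C(C)(C)C | intermediate
12 | lithium alkoxide of 13 | [Li+].[O-][C@@]1(/C=C/C(=C)CO[Si](C)(C)C(C)(C)C)C(Br)=CC=C[C@@]1(C)/C=C/O[Si](C)(C)C(C)(C)C | intermediate
13 | (1R,6S)-2-bromo-1-[(1E)-3-(TBS-oxymethyl)buta-1,3-dien-1-yl]-6-[(E)-2-(TBS-oxy)ethenyl]-6-methylcyclohexa-2,4-dien-1-ol | O[C@@]1(/C=C/C(=C)CO[Si](C)(C)C(C)(C)C)C(Br)=CC=C[C@@]1(C)/C=C/O[Si](C)(C)C(C)(C)C | intermediate
14 | potassium alkoxide of 13 | [K+].[O-][C@@]1(/C=C/C(=C)CO[Si](C)(C)C(C)(C)C)C(Br)=CC=C[C@@]1(C)/C=C/O[Si](C)(C)C(C)(C)C | intermediate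
15 | potassium 10-bromo-6α,12-bis(TBS-oxy)-14-norgermacra-1(10),2,4,8,11(13)-pentaen-9-olate | [K+].[O-]/C1=C\[C@@H](C(=C)CO[Si](C)(C)C(C)(C)C)[C@H](O[Si](C)(C)C(C)(C)C)/C=C(C)/C=C\C=C1\Br | intermediate
16 | 8α,10-dibromo-6α,12-bis(TBS-oxy)-14-norgermacra-1(10),2,4,11(13)-tetraen-9-one | O=C1[C@H](Br)[C@@H](C(=C)CO[Si](C)(C)C(C)(C)C)[C@H](O[Si](C)(C)C(C)(C)C)/C=C(C)/C=C\C=C1\Br | intermediate
17 | angelic acid, (Z)-2-methylbut-2-enoic acid | C/C=C(/C)C(=O)O | starting material
18 | (Z)-2-methylbut-2-en-1-ol | C/C=C(/C)CO | intermediate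
19 | [(2R,3S)-2,3-dimethyloxiran-2-yl]methanol | OC[C@@]1(C)O[C@H]1C | intermediate
20 | (2S,3S)-2,3-dimethyloxirane-2-carbaldehyde | O=C[C@@]1(C)O[C@H]1C | intermediate
21 | (2S,3S)-2,3-dimethyloxirane-2-carboxylic acid | OC(=O)[C@@]1(C)O[C@H]1C | intermediate
22 | cesium (2S,3S)-2,3-dimethyloxirane-2-carboxylate | [Cs+].[O-]C(=O)[C@@]1(C)O[C@H]1C | intermediate
23 | 10-bromo-8β-[(2S,3S)-2,3-dimethyloxirane-2-carbonyloxy]-6α,12-bis(TBS-oxy)-14-norgermacra-1(10),2,4,11(13)-tetraen-9-one | O=C1[C@@H](OC(=O)[C@@]2(C)O[C@H]2C)[C@@H](C(=C)CO[Si](C)(C)C(C)(C)C)[C@H](O[Si](C)(C)C(C)(C)C)/C=C(C)/C=C\C=C1\Br | intermediate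
24 | 9α-alcohol of 23 | O[C@@H]1[C@@H](OC(=O)[C@@]2(C)O[C@H]2C)[C@@H](C(=C)CO[Si](C)(C)C(C)(C)C)[C@H](O[Si](C)(C)C(C)(C)C)/C=C(C)/C=C\C=C1\Br | intermediate
25 | methyl 9α-hydroxy-8β-[(2S,3S)-2,3-dimethyloxirane-2-carbonyloxy]-6α,12-bis(TBS-oxy)germacra-1(10),2,4,11(13)-tetraen-14-oate | O[C@@H]1[C@@H](OC(=O)[C@@]2(C)O[C@H]2C)[C@@H](C(=C)CO[Si](C)(C)C(C)(C)C)[C@H](O[Si](C)(C)C(C)(C)C)/C=C(C)/C=C\C=C1\C(=O)OC | intermediate
26 | 9α-acetate of 25 | CC(=O)O[C@@H]1[C@@H](OC(=O)[C@@]2(C)O[C@H]2C)[C@@H](C(=C)CO[Si](C)(C)C(C)(C)C)[C@H](O[Si](C)(C)C(C)(C)C)/C=C(C)/C=C\C=C1\C(=O)OC | intermediate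
27 | methyl 9α-acetoxy-8β-[(2S,3S)-2,3-dimethyloxirane-2-carbonyloxy]-6α,12-dihydroxygermacra-1(10),2,4,11(13)-tetraen-14-oate | CC(=O)O[C@@H]1[C@@H](OC(=O)[C@@]2(C)O[C@H]2C)[C@@H](C(=C)CO)[C@H](O)/C=C(C)/C=C\C=C1\C(=O)OC | intermediate
28 | 6α-hydroxy-12-oxo analogue of 27 (hydroxy enal) | CC(=O)O[C@@H]1[C@@H](OC(=O)[C@@]2(C)O[C@H]2C)[C@@H](C(=C)C=O)[C@H](O)/C=C(C)/C=C\C=C1\C(=O)OC | intermediate
29 | 12-hydroxy-6α,12-epoxy lactol (C12 unassigned) | CC(=O)O[C@@H]1[C@@H](OC(=O)[C@@]2(C)O[C@H]2C)[C@H]3C(=C)C(O)O[C@@H]3/C=C(C)/C=C\C=C1\C(=O)OC | intermediate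
30 | methyl 9α-acetoxy-8β-[(2S,3S)-2,3-dimethyloxirane-2-carbonyloxy]germacra-1(10),2,4,11(13)-tetraen-12,6α-olid-14-oate | CC(=O)O[C@@H]1[C@@H](OC(=O)[C@@]2(C)O[C@H]2C)[C@H]3C(=C)C(=O)O[C@@H]3/C=C(C)/C=C\C=C1\C(=O)OC | intermediate
31 | 4α,5β-epoxide of 30 (germacra-1(10),2,11(13)-triene) | C=C1C(=O)O[C@H]2[C@H]1[C@H](OC(=O)[C@@]1(C)O[C@H]1C)[C@@H](OC(C)=O)/C(C(=O)OC)=C\C=C/[C@@]1(C)O[C@H]21 | intermediate
32 | CNP0077535.2 | C=C1C(=O)O[C@H]2[C@H]1[C@H](OC(=O)[C@@]1(C)O[C@H]1C)[C@@H](OC(C)=O)/C(C(=O)OC)=C\[C@H]1O[C@H]1[C@@]1(C)O[C@H]21 | target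

**Totals and risks**
Total step count: 18. Longest linear sequence: 13 steps (steps 1–4, 7, 8, 12–18; o-cresol to 32).

Step 2 is the most likely to fail: O- or para-allylation, attack at the C–Br carbon, low ee, or re-ionization of the dienone by zerovalent palladium. The fallback sets out from 2 and comes back at 3. Deprotonate 2 with NaH in toluene to give sodium 2-bromo-6-methylphenoxide F1. C-allylate this tight ion pair with allyl bromide (ortho delivery through the metal-bridged transition state, the classical route to 6-allylcyclohexa-2,4-dienones) to give racemic 6-allyl-2-bromo-6-methylcyclohexa-2,4-dien-1-one F2. Resolve F2 by preparative chiral SFC; the 6R enantiomer is 3.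

Step 8 is next: competing sigmatropic paths and, above all, the face on which the enolate is trapped, which decides C8. The fallback sets out from 13 and comes back at 23. If bromine proves to enter from the β face, generate potassium enolate 15 as before and trap it with 2-(phenylsulfonyl)-3-phenyloxaziridine, whose oxygen then arrives on that same face to give 10-bromo-8β-hydroxy-6α,12-bis(TBS-oxy)-14-norgermacra-1(10),2,4,11(13)-tetraen-9-one F3. Acylate F3 with retention using 2,4,6-trichlorobenzoic (2S,3S)-2,3-dimethyloxirane-2-carboxylic anhydride F4, made from acid 21 and 2,4,6-trichlorobenzoyl chloride (Et3N, then DMAP). This gives 23 directly and bypasses 16 and the SN2 step.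

Step 18 is third: face selectivity of the second epoxidation at C2=C3. The fallback sets out from 30 and comes back at 32. Stop at the 4,5-monoepoxide 31 (1.05 equiv mCPBA, 0 °C). Treat 31 with NBS in aqueous THF, so that bromonium formation on the face the peracid prefers and anti opening by water give the 2α-hydroxy-3β-bromo bromohydrin F5. Close F5 with K2CO3 in acetone (intramolecular SN2), which places the oxirane on the α face and gives 32.

**Further compounds**
F1 | step 2 | sodium 2-bromo-6-methylphenoxide | [Na+].[O-]c1c(C)cccc1Br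
F2 | step 2 | racemic 6-allyl-2-bromo-6-methylcyclohexa-2,4-dien-1-one | C=CCC1(C)C=CC=C(Br)C1=O
F3 | step 8 | 10-bromo-8β-hydroxy-6α,12-bis(TBS-oxy)-14-norgermacra-1(10),2,4,11(13)-tetraen-9-one | O=C1[C@@H](O)[C@@H](C(=C)CO[Si](C)(C)C(C)(C)C)[C@H](O[Si](C)(C)C(C)(C)C)/C=C(C)/C=C\C=C1\Br
F4 | step 8 | 2,4,6-trichlorobenzoic (2S,3S)-2,3-dimethyloxirane-2-carboxylic anhydride | O=C(OC(=O)[C@@]1(C)O[C@H]1C)c1c(Cl)cc(Cl)cc1Cl
F5 | step 18 | 2α-hydroxy-3β-bromo bromohydrin of 31 | C=C1C(=O)O[C@H]2[C@H]1[C@H](OC(=O)[C@@]1(C)O[C@H]1C)[C@@H](OC(C)=O)/C(C(=O)OC)=C\[C@@H](O)[C@H](Br)[C@@]1(C)O[C@H]21
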